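Readings and results were computed with constants of no real substance; the scatter is artificial.

In a one-step world the fraction of starting material left, f, falls as exp(−kt), so −ln f / t returns the same rate constant k from every reading, whatever the charge. We work with the fraction left and test this on the runs.

all flasks: catalyst 0.1 mol%

| flask | starting material | remark | time |
|---|---|---|---|
| Saturday's | 7.1 mM | run made earlier |  |
| Thursday's | 34 mM | run made earlier |  |
| dusk | 5.0 mM |  | 2.0 d |
| noon | 8.0 mM |  | 2.0 d |
| spring | 12 mM |  | 2.0 d |
| winter | 15 mM |  | 2.0 d |
| summer | 25 mM |  | 2.0 d |

- Saturday's (time / h: product / %, starting material / %): 3.00: 47.1, 25.4; 8.00: 92.7, 3.3; 15.0: 99.2, 0.2; 25.0: 99.6, 0; 30.0: 99.6, 0.5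
- Thursday's (time / h: product / %, starting material / %): 6.00: 91.3, 6.6; 15.0: 100.6, 0.2; 20.0: 98.1, 0; 25.0: 100.5, 0; 30.0: 101.1, 0

(scatter of a reading: 1 percentage point)

- amounts and yields of product count crystals too
- given per volume of solution although it is solid: crystals
- the earlier runs were read with a standard deviation of 1 percentage point
- what may be going on: starting material -> intermediate; catalyst + intermediate -> catalyst + product; crystals <-> product
- the concentration of product that is asked is that of its free form alone
- "hardly changes" means that all values lie within two and a half points (for a concentration: within two and a half percent of the largest)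

- [product] (only what is free in solution) at the end for dusk, noon, spring, winter, summer, in this order
- how the row runs (falls all the way / rises, then falls / rises all the way / hardly changes / falls, then rises)

Saturday's first row, 25.4% left after 3.00 h, gives 0.457 h⁻¹. Its second row, 3.3% after 8.00 h, gives 0.426 h⁻¹, but this reading is smaller than the first and carries the same scatter of 1 percentage point. Thursday's first row, 6.6% after 6.00 h from a charge of 34 mM against 7.1 mM, gives 0.453 h⁻¹. Later readings stand within 1 point of zero and add nothing. So we take the first rows of both charges, k = 0.455 h⁻¹, which makes τ, the half-life of starting material, 1.52 h.

The product column leaves the one-step world: Saturday's first row leaves 27.5% unaccounted for, which we place in intermediate. By 15.0 h the two columns add to 99.4%. The second step is pseudo-first-order in intermediate and goes with the catalyst, a fixed share of the charge, so the dusk flask should take about 21.3 h for the same closing, less than 2.0 d.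

The asked 2.0 d is 31.6 half-lives, and by our k starting material is down to 2.00% of the charge after 8.60 h. We therefore expect total product equal to the charge in each flask. Both runs count crystals as product, so they show no ceiling for the free form, and we commit to the charges themselves, rising all the way, with the top values open.

The forecast differs at the top, with 5 mM, 8 mM, 12 mM, 13 mM, 13 mM and rises all the way, and says of its ceiling: “That value is a guess, not a measurement”.

The flasks give 5.00 mM, 8.00 mM, 12.0 mM, 15.0 mM, 20.0 mM: rises all the way.

    starting material → intermediate (k = 0.00760 min⁻¹)
    catalyst + intermediate → catalyst + product (k = 1470 L mol⁻¹ min⁻¹)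
    crystals ⇌ product, rate k3*(cs3 - [product]) while solid is left; crystals form when [product] > cs3 (solubility = 20.0 mM, k = 0.343 min⁻¹)

In the summer flask starting material falls under 2.00% of its charge at 0.357 d, and the asked 2.0 d, which is 31.6 of our half-lives τ of 1.52 h, is 5.60 times that time, while the spring flask, charged with 12 mM against 25 mM, passes the same mark at 0.357 d. At 2.00 d the summer flask holds 0% starting material and 100% product, of which 20.0% is crystals, with free product at 20.0 mM.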